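**Strategy.** Ring A is disconnected from the pyranone ring C at C5–C6, C7–C8 and C8–C8a. A Dötz benzannulation of a pyranon-3-yl methoxycarbene chromium complex with ethynylboronic acid pinacol ester builds the whole benzo ring in one operation and delivers the para pair O5/O8 of ring A in differentiated form. O5 arrives as the carbene methyl ether, O8 as a free phenol from a carbonyl ligand, and C7 carries boron as a latent hydroxyl while C6 keeps hydrogen. The precursor is the fully substituted ring C (3-methoxy, 2-(4-prenyloxyphenyl)) with the carbene carbon on the future C4a and an unsubstituted CH at the future C8a.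

Key step: step 6

Remark: the alkyne is assumed to insert with its boron-bearing carbon next to the carbonyl-derived carbon C8 (steric control, as with other 1-alkynylboronates); compound 6 has one enolisable centre at C4 and is carried as the racemate/enol mixture, and the target has no stereocentre.

**Step 1**
Reactants: 1 methyl 4-hydroxybenzoate; 2 prenyl bromide (1-bromo-3-methylbut-2-ene)
Product: 3 methyl 4-[(3-methylbut-2-en-1-yl)oxy]benzoate
Conditions: K2CO3, acetone, 56 °C
Reagents that add atoms: none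
Why: Williamson ether synthesis, in which the phenoxide displaces the primary allylic bromide by SN2 while the methyl ester is untouched by carbonate.

**Step 2**
Reactants: 3 methyl 4-[(3-methylbut-2-en-1-yl)oxy]benzoate; 4 methyl 4-methoxyacetoacetate
Product: 6 methyl 4-methoxy-5-{4-[(3-methylbut-2-en-1-yl)oxy]phenyl}-3,5-dioxopentanoate, via dilithium dienolate of methyl 4-methoxyacetoacetate 5 (not isolated)
Conditions: 4 (2.2 equiv), LiN(iPr)2 (4.5 equiv), THF, −78 to 0 °C; then 3, 0 °C to rt; AcOH quench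
Reagents that add atoms: none
Why: Crossed Claisen condensation of the acetoacetate 2,4-dianion, which should acylate at its more nucleophilic γ-carbon with the non-enolisable benzoate while the excess dianion absorbs the more acidic product; the new C4 centre is enolisable and is not controlled.

**Step 3**
Reactants: 6 methyl 4-methoxy-5-{4-[(3-methylbut-2-en-1-yl)oxy]phenyl}-3,5-dioxopentanoate
Product: 8 methyl 5-methoxy-6-{4-[(3-methylbut-2-en-1-yl)oxy]phenyl}-4-oxo-4H-pyran-3-carboxylate, via enaminone 7 (not isolated)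
Conditions: Me2NCH(OMe)2 (1.2 equiv), toluene, rt; then AcOH (cat.), 60 °C
Reagents that add atoms: N,N-dimethylformamide dimethyl acetal, COC(OC)N(C)C
Why: Aminomethylenation of the only CH2 flanked by two carbonyls (C4 has a single hydrogen and cannot condense), followed by addition–elimination of the aryl ketone enol oxygen at the enamine carbon with loss of dimethylamine, is the standard 4-pyranone closure of 3,5-diketo esters.

**Step 4**
Reactants: 8 methyl 5-methoxy-6-{4-[(3-methylbut-2-en-1-yl)oxy]phenyl}-4-oxo-4H-pyran-3-carboxylate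
Product: 9 5-methoxy-6-{4-[(3-methylbut-2-en-1-yl)oxy]phenyl}-4-oxo-4H-pyran-3-carboxylic acid
Conditions: Me3SnOH (4 equiv), ClCH2CH2Cl, 70 °C; then cold 0.5 M HCl wash
Reagents that add atoms: trimethyltin hydroxide, C[Sn](C)(C)O
Why: Tin-mediated neutral ester hydrolysis is chosen because free hydroxide would add to the unsubstituted C2 of the 3-acylpyranone and open the ring, and hot mineral acid would cleave the prenyl ether.

**Step 5**
Reactants: 9 5-methoxy-6-{4-[(3-methylbut-2-en-1-yl)oxy]phenyl}-4-oxo-4H-pyran-3-carboxylic acid; 10 chromium hexacarbonyl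
Product: 14 pentacarbonyl{methoxy[5-methoxy-6-(4-[(3-methylbut-2-en-1-yl)oxy]phenyl)-4-oxo-4H-pyran-3-yl]methylidene}chromium, via acid chloride 11 (not isolated), via K2Cr(CO)5 12 (not isolated), via potassium acylchromate 13 (not isolated)
Conditions: (a) 9, Me2C=C(Cl)NMe2 (1.1 equiv), CH2Cl2, 0 °C to rt, evaporate; (b) separate flask: Cr(CO)6, C8K (2.1 equiv), THF, −78 to 0 °C; (c) 11 in THF added to 12 at −78 °C, then 0 °C; (d) Me3OBF4 (1.1 equiv), CH2Cl2, 0 °C
Reagents that add atoms: trimethyloxonium tetrafluoroborate, C[O+](C)C.F[B-](F)(F)F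
Why: Nucleophilic acyl substitution of the acid chloride by the pentacarbonylchromate dianion gives the acylchromate, whose anionic oxygen is methylated by the oxonium salt far faster than the pyranone carbonyl (the acid chloride route to alkoxycarbene complexes), and the chloroenamine makes the acid chloride without free HCl so the prenyl ether is safe.

**Step 6**
Reactants: 14 pentacarbonyl{methoxy[5-methoxy-6-(4-[(3-methylbut-2-en-1-yl)oxy]phenyl)-4-oxo-4H-pyran-3-yl]methylidene}chromium; 15 ethynylboronic acid pinacol ester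
Product: 17 8-hydroxy-3,5-dimethoxy-2-{4-[(3-methylbut-2-en-1-yl)oxy]phenyl}-7-(4,4,5,5-tetramethyl-1,3,2-dioxaborolan-2-yl)-4H-chromen-4-one, via ring A Cr(CO)3 complex 16 (not isolated)
Conditions: 15 (2 equiv), THF (0.05 M), 50 °C, Ar; then MeCN, air, rt
Reagents that add atoms: none
Why: Loss of one CO from 14 (the neighbouring C4 carbonyl can occupy the vacant site) lets the alkyne bind and insert into the Cr=C bond with its CH terminus joining the carbene carbon (C5–C6), and CO insertion then gives a chromium-bound vinylketene (C7–C8). Ring A closes by 6π-electrocyclisation of this dienylketene onto the pyranone CH carbon next to the ring oxygen (C8–C8a), and enolisation of the cyclohexadienone, driven by aromatisation, gives the 4-methoxyphenol, first as its Cr(CO)3 complex 16 and after air oxidation as free 17. The closest known reaction is the Dötz benzannulation of cycloalkenyl and heteroaryl methoxycarbene chromium complexes with 1-alkynylboronates. No stereocentre is formed. The step needs regioselective insertion (boron at C7, hydrogen at C6), which the size difference between the boryl group and hydrogen should secure, and it needs CO insertion to outrun cyclopentannulation, which chromium, the ether solvent and the ring-locked cis geometry of the pyranone double bond favour. The free CH at the future C8a allows the final tautomerisation, and the one-sided alkylation of the para pair O5/O8 is inherent to the mechanism.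

**Step 7**
Reactants: 17 8-hydroxy-3,5-dimethoxy-2-{4-[(3-methylbut-2-en-1-yl)oxy]phenyl}-7-(4,4,5,5-tetramethyl-1,3,2-dioxaborolan-2-yl)-4H-chromen-4-one
Product: 18 3,5,8-trimethoxy-2-{4-[(3-methylbut-2-en-1-yl)oxy]phenyl}-7-(4,4,5,5-tetramethyl-1,3,2-dioxaborolan-2-yl)-4H-chromen-4-one
Conditions: MeI, K2CO3, acetone, 40 °C
Reagents that add atoms: iodomethane, CI
Why: Williamson O-methylation of the only free phenol fixes the C8 methyl ether while C7 is still masked as the boronate, which is inert to mild carbonate.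

**Step 8**
Reactants: 18 3,5,8-trimethoxy-2-{4-[(3-methylbut-2-en-1-yl)oxy]phenyl}-7-(4,4,5,5-tetramethyl-1,3,2-dioxaborolan-2-yl)-4H-chromen-4-one
Product: 19 5-hydroxy-3,8-dimethoxy-2-{4-[(3-methylbut-2-en-1-yl)oxy]phenyl}-7-(4,4,5,5-tetramethyl-1,3,2-dioxaborolan-2-yl)-4H-chromen-4-one
Conditions: MgI2 (anhydrous, 2 equiv), THF–toluene, 60 °C; then cold 0.5 M HCl
Reagents that add atoms: none
Why: Chelation-controlled demethylation, in which magnesium bridges the C4 carbonyl and O5 in a six-membered chelate and iodide removes that methyl group by SN2, whereas O3 offers only a five-membered chelate and O8 and the prenyl ether are not chelated; running it before the boronate oxidation avoids a competing O7/O8 chelate.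

**Step 9**
Reactants: 19 5-hydroxy-3,8-dimethoxy-2-{4-[(3-methylbut-2-en-1-yl)oxy]phenyl}-7-(4,4,5,5-tetramethyl-1,3,2-dioxaborolan-2-yl)-4H-chromen-4-one
Product: 20 5,7-dihydroxy-3,8-dimethoxy-2-{4-[(3-methylbut-2-en-1-yl)oxy]phenyl}-4H-chromen-4-one
Conditions: NaBO3·4H2O (3 equiv), THF–H2O, rt
Reagents that add atoms: sodium perborate NaBO3 (used as the tetrahydrate), [Na+].[O-]OB=O
Why: Ipso-oxidation of the aryl boronate (peroxide adds to boron, the aryl group migrates from boron to oxygen, the borate ester hydrolyses) is mild enough to spare the prenyl alkene, the chromone and the phenols.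

**Compound list**
1 | methyl 4-hydroxybenzoate | COC(=O)c1ccc(O)cc1 | starting material
2 | prenyl bromide (1-bromo-3-methylbut-2-ene) | CC(C)=CCBr | starting material
3 | methyl 4-[(3-methylbut-2-en-1-yl)oxy]benzoate | COC(=O)c1ccc(OCC=C(C)C)cc1 | intermediate
4 | methyl 4-methoxyacetoacetate | COCC(=O)CC(=O)OC | starting material
5 | dilithium dienolate (2,4-dianion) of methyl 4-methoxyacetoacetate (formed in the flask; enolate geometry undefined) | [Li+].[Li+].COC=C([O-])C=C([O-])OC | intermediate
6 | methyl 4-methoxy-5-{4-[(3-methylbut-2-en-1-yl)oxy]phenyl}-3,5-dioxopentanoate (racemic at C4; enolisable) | COC(=O)CC(=O)C(OC)C(=O)c1ccc(OCC=C(C)C)cc1 | intermediate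
7 | methyl 2-[(dimethylamino)methylidene]-4-methoxy-5-{4-[(3-methylbut-2-en-1-yl)oxy]phenyl}-3,5-dioxopentanoate (formed in the flask; racemic; alkene geometry undefined) | COC(=O)C(=CN(C)C)C(=O)C(OC)C(=O)c1ccc(OCC=C(C)C)cc1 | intermediate
8 | methyl 5-methoxy-6-{4-[(3-methylbut-2-en-1-yl)oxy]phenyl}-4-oxo-4H-pyran-3-carboxylate | COC(=O)c1coc(-c2ccc(OCC=C(C)C)cc2)c(OC)c1=O | intermediate
9 | 5-methoxy-6-{4-[(3-methylbut-2-en-1-yl)oxy]phenyl}-4-oxo-4H-pyran-3-carboxylic acid | OC(=O)c1coc(-c2ccc(OCC=C(C)C)cc2)c(OC)c1=O | intermediate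
10 | chromium hexacarbonyl Cr(CO)6 | O=C=[Cr](=C=O)(=C=O)(=C=O)(=C=O)=C=O | starting material
11 | 5-methoxy-6-{4-[(3-methylbut-2-en-1-yl)oxy]phenyl}-4-oxo-4H-pyran-3-carbonyl chloride (formed in the flask) | ClC(=O)c1coc(-c2ccc(OCC=C(C)C)cc2)c(OC)c1=O | intermediate
12 | dipotassium pentacarbonylchromate K2Cr(CO)5 (formed in the flask) | [K+].[K+].O=C=[Cr-2](=C=O)(=C=O)(=C=O)=C=O | intermediate
13 | potassium pentacarbonyl(acyl)chromate of the pyranone acid, drawn as the oxidocarbene (formed in the flask) | [K+].[O-]C(=[Cr](=C=O)(=C=O)(=C=O)(=C=O)=C=O)c1coc(-c2ccc(OCC=C(C)C)cc2)c(OC)c1=O | intermediate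
14 | pentacarbonyl{methoxy[5-methoxy-6-(4-[(3-methylbut-2-en-1-yl)oxy]phenyl)-4-oxo-4H-pyran-3-yl]methylidene}chromium | COC(=[Cr](=C=O)(=C=O)(=C=O)(=C=O)=C=O)c1coc(-c2ccc(OCC=C(C)C)cc2)c(OC)c1=O | intermediate
15 | ethynylboronic acid pinacol ester | C#CB1OC(C)(C)C(C)(C)O1 | starting material
16 | Cr(CO)3 complex of 17, bound through the six carbons of ring A (formed in the flask; the hapto bond is written as two components) | COc1c(-c2ccc(OCC=C(C)C)cc2)oc2c(O)c(B3OC(C)(C)C(C)(C)O3)cc(OC)c2c1=O.O=C=[Cr](=C=O)=C=O | intermediate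
17 | 8-hydroxy-3,5-dimethoxy-2-{4-[(3-methylbut-2-en-1-yl)oxy]phenyl}-7-(4,4,5,5-tetramethyl-1,3,2-dioxaborolan-2-yl)-4H-chromen-4-one | COc1c(-c2ccc(OCC=C(C)C)cc2)oc2c(O)c(B3OC(C)(C)C(C)(C)O3)cc(OC)c2c1=O | intermediate
18 | 3,5,8-trimethoxy-2-{4-[(3-methylbut-2-en-1-yl)oxy]phenyl}-7-(4,4,5,5-tetramethyl-1,3,2-dioxaborolan-2-yl)-4H-chromen-4-one | COc1c(-c2ccc(OCC=C(C)C)cc2)oc2c(OC)c(B3OC(C)(C)C(C)(C)O3)cc(OC)c2c1=O | intermediate
19 | 5-hydroxy-3,8-dimethoxy-2-{4-[(3-methylbut-2-en-1-yl)oxy]phenyl}-7-(4,4,5,5-tetramethyl-1,3,2-dioxaborolan-2-yl)-4H-chromen-4-one | COc1c(-c2ccc(OCC=C(C)C)cc2)oc2c(OC)c(B3OC(C)(C)C(C)(C)O3)cc(O)c2c1=O | intermediate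
20 | 5,7-dihydroxy-3,8-dimethoxy-4'-prenyloxyflavone | COc1c(-c2ccc(OCC=C(C)C)cc2)oc2c(OC)c(O)cc(O)c2c1=O | target

**Total step count:** 9. **Longest linear sequence:** 9 steps (1 to 20).

**Steps most likely to fail**

Step 6. The terminal alkynylboronate may oligomerise or be taken up more than once, insertion may occur with the opposite orientation, or the C4 carbonyl may divert the vinylcarbene intermediate before CO insertion. The fallback sets out from 14 and returns at 20. It uses the internal, silyl-capped 4,4,5,5-tetramethyl-2-[(trimethylsilyl)ethynyl]-1,3,2-dioxaborolane, which has no terminal C–H and belongs to the disubstituted alkynylboronate class for which this chromium benzannulation is established. Under the conditions of step 6 it should give 8-hydroxy-3,5-dimethoxy-2-{4-[(3-methylbut-2-en-1-yl)oxy]phenyl}-7-(pinacolboryl)-6-(trimethylsilyl)-4H-chromen-4-one F1. Methylation (MeI, K2CO3) should give the 3,5,8-trimethoxy-6-silyl boronate F2, and MgI2 as in step 8 the 5-hydroxy-6-silyl boronate F3. NaBO3·4H2O should then give 5,7-dihydroxy-3,8-dimethoxy-6-(trimethylsilyl)-4'-prenyloxyflavone F4. In F4 silicon sits between two phenols and should be lost by ipso-protodesilylation (Bu4NF·3H2O in THF, if not already in the aqueous perborate medium) to give 20.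

Step 5. The strongly reducing K2Cr(CO)5 may attack or reduce the electrophilic pyranone instead of the acyl chloride, and the oxonium salt may alkylate the pyranone carbonyl oxygen in competition with the acylate. The fallback sets out from 13 (made as in step 5 with inverse addition at −78 °C) and returns at 14. It replaces direct O-alkylation by acylation and alcoholysis. Cation exchange with aqueous Me4NBr should give the isolable tetramethylammonium pentacarbonyl(acyl)chromate F5, which can be crystallised free of by-products. Acetyl bromide (CH2Cl2, −40 °C) should convert it into the acetoxycarbene complex F6, and methanol should exchange the acetoxy group to give 14.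

Step 8. Iodide may cleave the prenyl ether, or demethylation may extend to O3 or O8. The fallback sets out from 17, avoids Lewis acids and returns at 19. PhI(OAc)2 in MeCN–H2O at 0 °C should oxidise the 4-methoxyphenol to the 5,8-quinone, 3-methoxy-2-{4-[(3-methylbut-2-en-1-yl)oxy]phenyl}-7-(pinacolboryl)-4H-chromene-4,5,8-trione F7, with loss of the O5 methyl group. Na2S2O4 (EtOAc–H2O) should reduce it to the 5,8-dihydroxy-3-methoxy boronate F8. One equivalent of MeI with K2CO3 in acetone under argon should methylate only the non-chelated 8-hydroxyl, giving 19.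

**Further compounds**
F1 | step 6 | 8-hydroxy-3,5-dimethoxy-2-{4-[(3-methylbut-2-en-1-yl)oxy]phenyl}-7-(4,4,5,5-tetramethyl-1,3,2-dioxaborolan-2-yl)-6-(trimethylsilyl)-4H-chromen-4-one | COc1c(-c2ccc(OCC=C(C)C)cc2)oc2c(O)c(B3OC(C)(C)C(C)(C)O3)c([Si](C)(C)C)c(OC)c2c1=O
F2 | step 6 | 3,5,8-trimethoxy-2-{4-[(3-methylbut-2-en-1-yl)oxy]phenyl}-7-(4,4,5,5-tetramethyl-1,3,2-dioxaborolan-2-yl)-6-(trimethylsilyl)-4H-chromen-4-one | COc1c(-c2ccc(OCC=C(C)C)cc2)oc2c(OC)c(B3OC(C)(C)C(C)(C)O3)c([Si](C)(C)C)c(OC)c2c1=O
F3 | step 6 | 5-hydroxy-3,8-dimethoxy-2-{4-[(3-methylbut-2-en-1-yl)oxy]phenyl}-7-(4,4,5,5-tetramethyl-1,3,2-dioxaborolan-2-yl)-6-(trimethylsilyl)-4H-chromen-4-one | COc1c(-c2ccc(OCC=C(C)C)cc2)oc2c(OC)c(B3OC(C)(C)C(C)(C)O3)c([Si](C)(C)C)c(O)c2c1=O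
F4 | step 6 | 5,7-dihydroxy-3,8-dimethoxy-2-{4-[(3-methylbut-2-en-1-yl)oxy]phenyl}-6-(trimethylsilyl)-4H-chromen-4-one | COc1c(-c2ccc(OCC=C(C)C)cc2)oc2c(OC)c(O)c([Si](C)(C)C)c(O)c2c1=O
F5 | step 5 | tetramethylammonium pentacarbonyl(acyl)chromate of the pyranone acid, drawn as the oxidocarbene | C[N+](C)(C)C.[O-]C(=[Cr](=C=O)(=C=O)(=C=O)(=C=O)=C=O)c1coc(-c2ccc(OCC=C(C)C)cc2)c(OC)c1=O
F6 | step 5 | pentacarbonyl{acetoxy[5-methoxy-6-(4-[(3-methylbut-2-en-1-yl)oxy]phenyl)-4-oxo-4H-pyran-3-yl]methylidene}chromium | CC(=O)OC(=[Cr](=C=O)(=C=O)(=C=O)(=C=O)=C=O)c1coc(-c2ccc(OCC=C(C)C)cc2)c(OC)c1=O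
F7 | step 8 | 3-methoxy-2-{4-[(3-methylbut-2-en-1-yl)oxy]phenyl}-7-(4,4,5,5-tetramethyl-1,3,2-dioxaborolan-2-yl)-4H-chromene-4,5,8-trione | COC1=C(c2ccc(OCC=C(C)C)cc2)OC2=C(C1=O)C(=O)C=C(B3OC(C)(C)C(C)(C)O3)C2=O
F8 | step 8 | 5,8-dihydroxy-3-methoxy-2-{4-[(3-methylbut-2-en-1-yl)oxy]phenyl}-7-(4,4,5,5-tetramethyl-1,3,2-dioxaborolan-2-yl)-4H-chromen-4-one | COc1c(-c2ccc(OCC=C(C)C)cc2)oc2c(O)c(B3OC(C)(C)C(C)(C)O3)cc(O)c2c1=O
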